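**Plan**
- Retrosynthesis: remove the two O-methyl groups, open the lactone at C1–O2, then cut the benzene ring at C3a–C7a (phthalide numbering: C1 carbonyl, O2, C3 carbinol, C3a, C4–C7, C7a).
- Enabling feature: ring atoms C3a, C4, C5, C6, C7, C7a carry oxygen at C5 and C7, the C1 carbonyl on C7a and the C3 carbinol on C3a. This is a resorcylate, i.e. a 3,5,7-triketo ester folded so that the ester α-carbon (C7a) adds to the last ketone (C3a).
- The triketo ester is masked as a diketo-dioxinone, cut at C3a–C4 (Claisen) into a keto-dioxinone (itself cut at C5–C6) and an (S)-α-silyloxy N-methoxy-N-methylamide. The amide chain is cut at C1'–C2' of the side chain (epoxide opening).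
- Forward: bromo ketal chain, Grignard opening of the glycidyl ether, α-silyloxy amide, Claisen union with the dioxinone piece, benzene ring (step 11), lactone ring (step 12), O-methylation.
- Stereochemistry: the only stereocentre, C3 (S), is C2 of (S)-benzyl glycidyl ether; no bond to it is made or broken afterwards.

Key step: step 11

Remark: the 1,3-dicarbonyl and polycarbonyl compounds of the route are named and drawn as keto tautomers although they are expected to be largely enolised.

**Step 1**
Reactants: 1 12-bromododecanoic acid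
Product: 3 12-bromo-N-methoxy-N-methyldodecanamide, via 12-bromododecanoyl chloride 2 (not isolated)
Conditions: (COCl)2, cat. DMF, CH2Cl2, 0 °C to rt, concentrate; then MeNH(OMe)·HCl, Et3N, CH2Cl2, 0 °C
Reagents that add atoms: N,O-dimethylhydroxylamine hydrochloride, CNOC.Cl
Why: Acid chloride formation followed by amidation (Weinreb amide synthesis) is routine for ω-bromo acids, and the primary bromide is inert to Et3N at 0 °C.

**Step 2**
Reactants: 3 12-bromo-N-methoxy-N-methyldodecanamide
Product: 4 13-bromotridecan-2-one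
Conditions: MeMgBr (1.2 equiv), THF, −10 to 0 °C; 1 M HCl
Reagents that add atoms: methylmagnesium bromide, C[Mg]Br
Why: In the Weinreb ketone synthesis the N-methoxy-N-methylamide accepts only one equivalent of Grignard reagent, and a primary alkyl bromide does not react with MeMgBr at this temperature.

**Step 3**
Reactants: 4 13-bromotridecan-2-one
Product: 5 2-(11-bromoundecyl)-2-methyl-1,3-dioxolane
Conditions: HOCH2CH2OH, cat. p-TsOH·H2O, toluene, reflux, Dean–Stark trap
Reagents that add atoms: ethylene glycol, OCCO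
Why: Acid-catalysed ketalisation with azeotropic removal of water should mask the ketone so that the bromide can later be turned into a Grignard reagent.

**Step 4**
Reactants: 5 2-(11-bromoundecyl)-2-methyl-1,3-dioxolane; 6 (S)-benzyl glycidyl ether
Product: 8 (2S)-1-(benzyloxy)-14-(2-methyl-1,3-dioxolan-2-yl)tetradecan-2-ol, via Grignard reagent 7 (not isolated)
Conditions: Mg turnings, cat. I2, THF, 45 °C; then 6, CuI (10 mol%), THF, −30 to 0 °C; sat. aq NH4Cl
Reagents that add atoms: none
Why: The copper-catalysed Grignard opening of a terminal epoxide is an SN2 attack at the unsubstituted carbon, so the C1'–C2' bond forms while the stereocentre of 6 is untouched and appears as (S) in 8.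

**Step 5**
Reactants: 8 (2S)-1-(benzyloxy)-14-(2-methyl-1,3-dioxolan-2-yl)tetradecan-2-ol
Product: 9 (2S)-1-(benzyloxy)-2-(tert-butyldimethylsilyloxy)-14-(2-methyl-1,3-dioxolan-2-yl)tetradecane
Conditions: TBSCl, imidazole, DMF, rt
Reagents that add atoms: tert-butyldimethylsilyl chloride, CC(C)(C)[Si](C)(C)Cl
Why: Imidazole-promoted silylation of a secondary alcohol is a standard protection and the basic medium leaves the dioxolane intact.

**Step 6**
Reactants: 9 (2S)-1-(benzyloxy)-2-(tert-butyldimethylsilyloxy)-14-(2-methyl-1,3-dioxolan-2-yl)tetradecane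
Product: 10 (2S)-2-(tert-butyldimethylsilyloxy)-14-(2-methyl-1,3-dioxolan-2-yl)tetradecan-1-ol
Conditions: H2 (1 atm), 10% Pd/C, EtOAc, rt
Reagents that add atoms: none
Why: Hydrogenolysis of the benzyl ether in a neutral aprotic solvent should free the primary alcohol without cleaving the silyl ether or the ketal and without silyl migration.

**Step 7**
Reactants: 10 (2S)-2-(tert-butyldimethylsilyloxy)-14-(2-methyl-1,3-dioxolan-2-yl)tetradecan-1-ol
Product: 11 (2S)-2-(tert-butyldimethylsilyloxy)-14-(2-methyl-1,3-dioxolan-2-yl)tetradecanoic acid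
Conditions: TEMPO (cat.), NaOCl (cat.), NaClO2 (2 equiv), MeCN, pH 6.7 phosphate buffer, 35 °C; extraction at pH 4
Reagents that add atoms: sodium chlorite, [Na+].[O-]Cl=O
Why: The TEMPO-catalysed chlorite oxidation takes a primary alcohol to the acid at near-neutral pH, which should spare the ketal and silyl ether and not epimerise the α-silyloxy centre.

**Step 8**
Reactants: 11 (2S)-2-(tert-butyldimethylsilyloxy)-14-(2-methyl-1,3-dioxolan-2-yl)tetradecanoic acid
Product: 13 (2S)-2-(tert-butyldimethylsilyloxy)-N-methoxy-N-methyl-14-(2-methyl-1,3-dioxolan-2-yl)tetradecanamide, via acyl imidazolide 12 (not isolated)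
Conditions: 1,1'-carbonyldiimidazole, CH2Cl2, rt; then MeNH(OMe)·HCl, rt
Reagents that add atoms: N,O-dimethylhydroxylamine hydrochloride, CNOC.Cl
Why: Activation as the acyl imidazolide and aminolysis (Weinreb amide formation) proceeds under nearly neutral conditions that should not racemise an α-silyloxy acid.

**Step 9**
Reactants: 14 2,2,6-trimethyl-4H-1,3-dioxin-4-one
Product: 16 2,2-dimethyl-6-(2-oxopropyl)-4H-1,3-dioxin-4-one, via lithium dienolate 15 (not isolated)
Conditions: LiN(SiMe3)2 (1.05 equiv), THF, −78 °C; AcCl (0.5 equiv), −78 °C; 1 M HCl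
Reagents that add atoms: acetyl chloride, CC(Cl)=O
Why: Kinetic γ-deprotonation gives the cross-conjugated dienolate, which is C-acylated at the γ-carbon (Claisen-type acylation, C5–C6 bond), half of the dienolate serving as base for the more acidic product.

**Step 10**
Reactants: 16 2,2-dimethyl-6-(2-oxopropyl)-4H-1,3-dioxin-4-one; 13 (2S)-2-(tert-butyldimethylsilyloxy)-N-methoxy-N-methyl-14-(2-methyl-1,3-dioxolan-2-yl)tetradecanamide
Product: 18 6-[(5S)-5-(tert-butyldimethylsilyloxy)-17-(2-methyl-1,3-dioxolan-2-yl)-2,4-dioxoheptadecyl]-2,2-dimethyl-4H-1,3-dioxin-4-one, via dilithium dienediolate 17 (not isolated)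
Conditions: 16 (2.2 equiv), LiN(iPr)2 (4.5 equiv), THF, −78 °C; then 13 (1.0 equiv), −78 to −30 °C; AcOH, −78 °C
Reagents that add atoms: none
Why: In this crossed Claisen condensation the terminal carbanion of the dienediolate, its most nucleophilic site, is acylated once by the N-methoxy-N-methylamide (C3a–C4 bond), and at low temperature the α-silyloxy stereocentre should not be enolised.

**Step 11**
Reactants: 18 6-[(5S)-5-(tert-butyldimethylsilyloxy)-17-(2-methyl-1,3-dioxolan-2-yl)-2,4-dioxoheptadecyl]-2,2-dimethyl-4H-1,3-dioxin-4-one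
Product: 22 methyl 2-[(1S)-1-(tert-butyldimethylsilyloxy)-13-(2-methyl-1,3-dioxolan-2-yl)tridecyl]-4,6-dihydroxybenzoate, via acylketene 19 (not isolated), via triketo ester 20 (not isolated), via cyclic aldol adduct 21 (not isolated)
Conditions: MeOH (20 equiv), toluene, 110 °C (sealed tube); then Cs2CO3 (2 equiv), MeOH, 0 °C to rt; AcOH to pH 5, rt
Reagents that add atoms: methanol, CO
Why: Heating 18 should expel acetone by a retro-hetero-Diels–Alder reaction to give acylketene 19, which the excess methanol traps as triketo ester 20; Cs2CO3 then ionises the ester α-methylene (the future C7a), which adds to the ketone next to the silyloxy carbon (the future C3a) to give 21, and loss of water with enolisation of the two remaining ring ketones gives arene 22. The closest known reaction type is the ketene-capture and aldol aromatisation of diketo-dioxinones to resorcylates, here with an α-silyloxy ketone as the acceptor. The benzene ring closes by a 6-(enolendo)-exo-trig aldol addition that forms the C3a–C7a bond. No lasting stereocentre is created (the two ring centres of 21 vanish on aromatisation), and the (S) carbinol should be kept because the doubly activated methylenes are ionised long before its C–H, which becomes a non-acidic benzylic C–H once the ring is aromatic. The step needs C-cyclisation of C7a onto C3a in preference to pyranone formation (enol oxygen onto the ketene or ester), furanone formation and Claisen closure onto the ester; the large excess of methanol, the mild carbonate base, the silyl cap on the α-oxygen and the inductively activated α-silyloxy ketone should secure this.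

**Step 12**
Reactants: 22 methyl 2-[(1S)-1-(tert-butyldimethylsilyloxy)-13-(2-methyl-1,3-dioxolan-2-yl)tridecyl]-4,6-dihydroxybenzoate
Product: 23 (3S)-5,7-dihydroxy-3-(13-oxotetradecyl)-2-benzofuran-1(3H)-one
Conditions: 2 M aq HCl, THF, 45 °C
Reagents that add atoms: water, O
Why: Acid hydrolysis removes the silyl ether and the dioxolane, and the freed benzylic alcohol lactonises onto the ortho methyl ester (5-exo-trig acyl substitution); the C3–O bond is never broken and the meta-placed phenols cannot stabilise a benzylic cation, so the configuration should be retained.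

**Step 13**
Reactants: 23 (3S)-5,7-dihydroxy-3-(13-oxotetradecyl)-2-benzofuran-1(3H)-one
Product: 24 CJ-13,108, (3S)-5,7-dimethoxy-3-(13-oxotetradecyl)-2-benzofuran-1(3H)-one
Conditions: MeI (excess), K2CO3, acetone, reflux
Reagents that add atoms: iodomethane, CI
Why: Williamson O-methylation with a carbonate base should alkylate both phenols, including the hydrogen-bonded C7 hydroxyl on heating, while the base is too weak to enolise the methyl ketone or deprotonate C3.

**Compound list**
1 | 12-bromododecanoic acid | OC(=O)CCCCCCCCCCCBr | starting material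
2 | 12-bromododecanoyl chloride | ClC(=O)CCCCCCCCCCCBr | intermediate (not isolated)
3 | 12-bromo-N-methoxy-N-methyldodecanamide | CON(C)C(=O)CCCCCCCCCCCBr | intermediate
4 | 13-bromotridecan-2-one | CC(=O)CCCCCCCCCCCBr | intermediate
5 | 2-(11-bromoundecyl)-2-methyl-1,3-dioxolane | CC1(CCCCCCCCCCCBr)OCCO1 | intermediate
6 | (S)-benzyl glycidyl ether, (2S)-2-(benzyloxymethyl)oxirane | [C@@H]1(COCc2ccccc2)CO1 | starting material
7 | [11-(2-methyl-1,3-dioxolan-2-yl)undecyl]magnesium bromide | Br[Mg]CCCCCCCCCCCC1(C)OCCO1 | intermediate (not isolated)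
8 | (2S)-1-(benzyloxy)-14-(2-methyl-1,3-dioxolan-2-yl)tetradecan-2-ol | c1ccccc1COC[C@H](CCCCCCCCCCCCC2(C)OCCO2)O | intermediate
9 | (2S)-1-(benzyloxy)-2-(tert-butyldimethylsilyloxy)-14-(2-methyl-1,3-dioxolan-2-yl)tetradecane | c1ccccc1COC[C@H](CCCCCCCCCCCCC2(C)OCCO2)O[Si](C)(C)C(C)(C)C | intermediate
10 | (2S)-2-(tert-butyldimethylsilyloxy)-14-(2-methyl-1,3-dioxolan-2-yl)tetradecan-1-ol | OC[C@H](CCCCCCCCCCCCC1(C)OCCO1)O[Si](C)(C)C(C)(C)C | intermediate
11 | (2S)-2-(tert-butyldimethylsilyloxy)-14-(2-methyl-1,3-dioxolan-2-yl)tetradecanoic acid | OC(=O)[C@H](CCCCCCCCCCCCC1(C)OCCO1)O[Si](C)(C)C(C)(C)C | intermediate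
12 | 1-[(2S)-2-(tert-butyldimethylsilyloxy)-14-(2-methyl-1,3-dioxolan-2-yl)tetradecanoyl]-1H-imidazole | O=C(n1ccnc1)[C@H](CCCCCCCCCCCCC1(C)OCCO1)O[Si](C)(C)C(C)(C)C | intermediate (not isolated)
13 | (2S)-2-(tert-butyldimethylsilyloxy)-N-methoxy-N-methyl-14-(2-methyl-1,3-dioxolan-2-yl)tetradecanamide | CON(C)C(=O)[C@H](CCCCCCCCCCCCC1(C)OCCO1)O[Si](C)(C)C(C)(C)C | intermediate
14 | 2,2,6-trimethyl-4H-1,3-dioxin-4-one | CC1=CC(=O)OC(C)(C)O1 | starting material
15 | lithium 2,2-dimethyl-6-methylidene-6H-1,3-dioxin-4-olate | [Li]OC1=CC(=C)OC(C)(C)O1 | intermediate (not isolated)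
16 | 2,2-dimethyl-6-(2-oxopropyl)-4H-1,3-dioxin-4-one | CC(=O)CC1=CC(=O)OC(C)(C)O1 | intermediate
17 | dilithium 2,2-dimethyl-6-(2-oxidoprop-2-en-1-ylidene)-6H-1,3-dioxin-4-olate | [Li]OC(=C)C=C1C=C(O[Li])OC(C)(C)O1 | intermediate (not isolated)
18 | 6-[(5S)-5-(tert-butyldimethylsilyloxy)-17-(2-methyl-1,3-dioxolan-2-yl)-2,4-dioxoheptadecyl]-2,2-dimethyl-4H-1,3-dioxin-4-one | CC1(C)OC(=O)C=C(CC(=O)CC(=O)[C@H](CCCCCCCCCCCCC2(C)OCCO2)O[Si](C)(C)C(C)(C)C)O1 | intermediate
19 | (8S)-8-(tert-butyldimethylsilyloxy)-20-(2-methyl-1,3-dioxolan-2-yl)icos-1-ene-1,3,5,7-tetrone (acylketene) | O=C=CC(=O)CC(=O)CC(=O)[C@H](CCCCCCCCCCCCC1(C)OCCO1)O[Si](C)(C)C(C)(C)C | intermediate (not isolated)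
20 | methyl (8S)-8-(tert-butyldimethylsilyloxy)-20-(2-methyl-1,3-dioxolan-2-yl)-3,5,7-trioxoicosanoate | COC(=O)CC(=O)CC(=O)CC(=O)[C@H](CCCCCCCCCCCCC1(C)OCCO1)O[Si](C)(C)C(C)(C)C | intermediate (not isolated)
21 | methyl 2-[(1S)-1-(tert-butyldimethylsilyloxy)-13-(2-methyl-1,3-dioxolan-2-yl)tridecyl]-2-hydroxy-4,6-dioxocyclohexane-1-carboxylate (ring centres undefined, lost on aromatisation) | COC(=O)C1C(=O)CC(=O)CC1(O)[C@H](CCCCCCCCCCCCC2(C)OCCO2)O[Si](C)(C)C(C)(C)C | intermediate (not isolated)
22 | methyl 2-[(1S)-1-(tert-butyldimethylsilyloxy)-13-(2-methyl-1,3-dioxolan-2-yl)tridecyl]-4,6-dihydroxybenzoate | COC(=O)c1c(O)cc(O)cc1[C@H](CCCCCCCCCCCCC2(C)OCCO2)O[Si](C)(C)C(C)(C)C | intermediate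
23 | (3S)-5,7-dihydroxy-3-(13-oxotetradecyl)-2-benzofuran-1(3H)-one | Oc1cc(O)c2c(c1)[C@H](CCCCCCCCCCCCC(C)=O)OC2=O | intermediate
24 | CJ-13,108, (3S)-5,7-dimethoxy-3-(13-oxotetradecyl)-2-benzofuran-1(3H)-one | COc1cc(OC)c2c(c1)[C@H](CCCCCCCCCCCCC(C)=O)OC2=O | target

**Step count**
Total: 13 steps. Longest linear sequence: 12 steps (steps 1–8 and 10–13, from 12-bromododecanoic acid); step 9 is a one-step side branch.

**Steps most likely to fail**

Step 11. The acylketene may be captured by the internal enol oxygen to give a 4-hydroxy-2-pyranone before methanol adds. The carbocycle may also stall as the hydrated aldol adduct, and the acid needed to dehydrate it may start to remove the silyl ether or ketal. The fallback sets out from 18 and keeps the dioxinone ring, so that no ketene is generated. Et3N in CH2Cl2 at room temperature ionises the methylene between the dioxinone and the first ketone. The resulting dienolate attacks through dioxinone C5 onto the same α-silyloxy ketone, forming the same C3a–C7a bond, and spontaneous dehydration should give 7-hydroxy-2,2-dimethyl-5-[(1S)-1-(tert-butyldimethylsilyloxy)-13-(2-methyl-1,3-dioxolan-2-yl)tridecyl]-4H-1,3-benzodioxin-4-one F1. K2CO3 in MeOH at room temperature then opens the aryl acetonide ester by methanolysis, and the route is rejoined at 22.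

Step 10. Proton transfer from the acidic diketone product, slow addition to the α-branched amide, O-acylation or partial enolisation of the α-silyloxy amide may consume the dianion and leave the amide unreacted or epimerised. The fallback sets out from 10 and replaces the acylation by an aldol addition and oxidation. Dess–Martin periodinane (NaHCO3, CH2Cl2) should give (2S)-2-(tert-butyldimethylsilyloxy)-14-(2-methyl-1,3-dioxolan-2-yl)tetradecanal F2. Addition of this aldehyde to the dienediolate 17 (from 16 and LiN(iPr)2, THF, −78 °C) should give 6-[(5S)-5-(tert-butyldimethylsilyloxy)-4-hydroxy-17-(2-methyl-1,3-dioxolan-2-yl)-2-oxoheptadecyl]-2,2-dimethyl-4H-1,3-dioxin-4-one F3 as a mixture of carbinol epimers, which does not matter. A second Dess–Martin oxidation returns the route to 18; compounds 11 to 13 are bypassed.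

Step 9. The product is more acidic than the starting dioxinone, so proton transfer quenches dienolate, and the product enolate can be acylated again at oxygen or carbon. The fallback sets out from 14 and builds the ketone by a vinylogous Mukaiyama aldol reaction and oxidation. LiN(iPr)2 and Me3SiCl in THF at −78 °C should give trimethyl[(2,2-dimethyl-6-methylidene-6H-1,3-dioxin-4-yl)oxy]silane F4. Its BF3·OEt2-promoted addition to acetaldehyde in CH2Cl2 at −78 °C should give racemic 6-(2-hydroxypropyl)-2,2-dimethyl-4H-1,3-dioxin-4-one F5. Dess–Martin oxidation of the secondary alcohol returns the route to 16.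

**Further compounds**
F1 | step 11 | 7-hydroxy-2,2-dimethyl-5-[(1S)-1-(tert-butyldimethylsilyloxy)-13-(2-methyl-1,3-dioxolan-2-yl)tridecyl]-4H-1,3-benzodioxin-4-one | CC1(C)OC(=O)c2c(O1)cc(O)cc2[C@H](CCCCCCCCCCCCC3(C)OCCO3)O[Si](C)(C)C(C)(C)C
F2 | step 10 | (2S)-2-(tert-butyldimethylsilyloxy)-14-(2-methyl-1,3-dioxolan-2-yl)tetradecanal | O=C[C@H](CCCCCCCCCCCCC1(C)OCCO1)O[Si](C)(C)C(C)(C)C
F3 | step 10 | 6-[(5S)-5-(tert-butyldimethylsilyloxy)-4-hydroxy-17-(2-methyl-1,3-dioxolan-2-yl)-2-oxoheptadecyl]-2,2-dimethyl-4H-1,3-dioxin-4-one | CC1(C)OC(=O)C=C(CC(=O)CC(O)[C@H](CCCCCCCCCCCCC2(C)OCCO2)O[Si](C)(C)C(C)(C)C)O1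
F4 | step 9 | trimethyl[(2,2-dimethyl-6-methylidene-6H-1,3-dioxin-4-yl)oxy]silane | C=C1C=C(O[Si](C)(C)C)OC(C)(C)O1
F5 | step 9 | 6-(2-hydroxypropyl)-2,2-dimethyl-4H-1,3-dioxin-4-one (racemic) | CC(O)CC1=CC(=O)OC(C)(C)O1
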